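The ten-membered ring contains six contiguous atoms, C5–C10, in which the C10 methyl is para to the C7 isopropenyl group. With a temporary C5–C10 bond drawn, these atoms are the ring of (S)-carvone. The C3–C4 epoxide is cis, so its parent Z-olefin fits into a cyclohexene. The C4–C5 bond is therefore made as a six-ring closure. In iodo keto stannane 11, a carvone-derived cyclohexanone whose C10 carries the C1–C4 chain, the (Z)-alkenyllithium C4 adds to ketone C5. The resulting trans-decalinol fixes the olefin geometry and directs the epoxidation through its C5 hydroxyl. It also holds C9–Sn antiperiplanar to C5–C10, so an oxidative Grob-type scission then unfolds the (E)-cyclodecene.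

Key step: step 7

Convention: target ring atoms are C1 (CH–OAng), C2 (CH2), C3 and C4 (epoxide CH and CMe), C5 (CH–OAc), C6 (CH–OSen), C7 (CH–isopropenyl), C8 (CH2), C9 (CH–OAc) and C10 (C(Me)OH). These locants are kept for all intermediates. In six-ring and decalin intermediates, β is the face that carries the C7 isopropenyl group and α is the other face.

Step 1
Reactants: 1 3-[(tert-butyldimethylsilyl)oxy]propanal
Product: 2 (Z)-tert-butyl[(4-iodopent-3-en-1-yl)oxy]dimethylsilane
Conditions: EtPPh3I, n-BuLi, THF, rt; I2, −78 °C; NaHMDS, −20 °C; then 1, −78 °C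
Reagents that add atoms: ethyltriphenylphosphonium iodide, CC[P+](c1ccccc1)(c1ccccc1)c1ccccc1.[I-]; iodine, II
Why: Stork–Zhao-type Wittig olefination with the non-stabilised α-iodo ylide Ph3P=C(I)CH3, whose kinetic cis-oxaphosphetane should give the (Z)-2-iodoalkene.

Step 2
Reactants: 2 (Z)-tert-butyl[(4-iodopent-3-en-1-yl)oxy]dimethylsilane
Product: 3 (Z)-4-iodopent-3-en-1-ol
Conditions: HF (48 % aq), MeCN, 0 °C
Reagents that add atoms: none
Why: Fluoride-driven cleavage of a primary silyl ether, to which the alkenyl iodide is inert.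

Step 3
Reactants: 3 (Z)-4-iodopent-3-en-1-ol
Product: 4 (Z)-4-iodopent-3-enal
Conditions: Dess–Martin periodinane, CH2Cl2, 0 °C; used at once
Reagents that add atoms: none
Why: The Dess–Martin oxidation is fast and non-basic, so the β,γ-unsaturated aldehyde should form without drift of the double bond into conjugation.

Step 4
Reactants: 5 (S)-(+)-carvone; 4 (Z)-4-iodopent-3-enal
Product: 8 (2S,3S,5R)-2-[(1S,3Z)-4-iodo-1-(triethylsilyloxy)pent-3-en-1-yl]-2-methyl-5-(prop-1-en-2-yl)-3-(tributylstannyl)cyclohexan-1-one (9α-SnBu3, 10α-Me, 10β-side chain, 7β-isopropenyl), via lithium enolate 6 (not isolated), via lithium aldolate 7 (not isolated)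
Conditions: (Bu3Sn)2, n-BuLi, THF, 0 °C; 5, −78 °C; 4, −78 °C; TESOTf, −78 → −40 °C
Reagents that add atoms: hexabutylditin, CCCC[Sn](CCCC)(CCCC)[Sn](CCCC)(CCCC)CCCC; triethylsilyl triflate, CC[Si](CC)(CC)OS(=O)(=O)C(F)(F)F
Why: Tandem conjugate addition–aldol–silylation in which Bu3SnLi adds 1,4 axially and anti to the isopropenyl group (C9, α), the ring (E)-enolate 6 meets the aldehyde anti to the bulky stannyl group (C10, side chain β) through a closed Zimmerman–Traxler chair with the aldehyde residue equatorial (anti aldol, 1S), and O-silylation of 7 blocks the retro-aldol.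

Step 5
Reactants: 8 keto stannane
Product: 10 (2S,3S,5R,6R)-6-hydroxy derivative of 8 (6α-OH, trans to the isopropenyl group), via potassium enolate 9 (not isolated)
Conditions: KHMDS, THF, −78 °C; 2-(phenylsulfonyl)-3-phenyloxaziridine, −78 °C; AcOH
Reagents that add atoms: 2-(phenylsulfonyl)-3-phenyloxaziridine, O=S(=O)(c1ccccc1)N1OC1c1ccccc1
Why: Enolate oxidation with an N-sulfonyloxaziridine, in which only C6 can be deprotonated (C10 is quaternary) and the reagent should attack anti to the neighbouring isopropenyl group and the C10 side chain to give the 6α-alcohol.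

Step 6
Reactants: 10 6α-hydroxy ketone
Product: 11 (2S,3S,5R,6S)-2-[(1S,3Z)-4-iodo-1-(triethylsilyloxy)pent-3-en-1-yl]-2-methyl-6-[(3-methylbut-2-enoyl)oxy]-5-(prop-1-en-2-yl)-3-(tributylstannyl)cyclohexan-1-one (6β-OSen)
Conditions: 3-methylbut-2-enoic acid, PPh3, DIAD, toluene, 0 °C → rt
Reagents that add atoms: 3-methylbut-2-enoic acid, CC(C)=CC(=O)O
Why: Mitsunobu esterification, whose SN2 displacement of the oxyphosphonium group is accelerated by the adjacent carbonyl, inverts C6 and installs the final senecioate on the β face in the same operation.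

Step 7
Reactants: 11 iodo keto stannane
Product: 13 trans-decalinol (5β-OH, 10α-Me, C3=C4 with Me on C4, 1β-OTES (1S), 6β-OSen, 7β-isopropenyl, 9α-SnBu3), via alkenyllithium 12 (not isolated)
Conditions: t-BuLi (2.1 equiv), Et2O–THF, −100 → −78 °C; AcOH, −78 °C
Reagents that add atoms: none
Why: Iodine–lithium exchange at the (Z)-alkenyl iodide outruns carbonyl addition of t-BuLi and gives alkenyllithium 12 with retention, and its C4 then adds to the C5 ketone; the type is the halogen–metal-exchange-initiated intramolecular 1,2-addition of iodoalkenyl ketones. One ring is closed, cyclohexene ring A (C10–C1–C2–C3=C4–C5), by a 6-exo-trig attack on C=O that only the Z isomer can reach. The single new stereocentre, C5, is controlled by the chair of 11 that places C9–Sn, C6–O and the side chain equatorial and the C7 isopropenyl group axial: this group shields the β (axial) face of C5, so C4 should enter equatorially from the α face and the carbinol oxygen becomes β-axial, which is a trans-decalin. The step needs the ketone to react before the senecioate and without enolisation at C6; this rests on the six-membered transition state at −100 °C and on the low electrophilicity of the β,β-disubstituted enoate, and the secondary alkyl–tin bond does not exchange. In 13 the C9–Sn and C5–C10 bonds are antiperiplanar and the C5–OH lies over the β face of C3=C4, which is what steps 8 and 9 use.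

Step 8
Reactants: 13 trans-decalinol
Product: 14 3β,4β-epoxide of 13 (3R,4R)
Conditions: VO(acac)2 (cat.), t-BuOOH, CH2Cl2, 0 °C
Reagents that add atoms: tert-butyl hydroperoxide, CC(C)(C)OO
Why: Hydroxyl-directed vanadium-catalysed epoxidation of a cyclic allylic alcohol, in which the peroxide bound to the pseudo-axial 5β-alkoxide is delivered to the β face of C3=C4 (setting C3 and C4) and the allylic trisubstituted olefin should react far faster than the isopropenyl group or the electron-poor enoate.

Step 9
Reactants: 14 epoxy decalinol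
Product: 15 (1S,3R,4R,6S,7R,9E)-3,4-epoxy-4,10-dimethyl-6-[(3-methylbut-2-enoyl)oxy]-7-(prop-1-en-2-yl)-1-(triethylsilyloxy)cyclodec-9-en-5-one
Conditions: Pb(OAc)4, CH2Cl2, 0 °C → rt
Reagents that add atoms: none
Why: Oxidative Grob-type 1,4-fragmentation of a γ-hydroxyalkylstannane, in which the lead alkoxide collapses to the C5 ketone while the antiperiplanar C5–C10 and C9–Sn bonds break together, so the equatorial C1 and C8 end up trans on the new C9=C10 bond (E) and the ten-membered ring is released under non-basic conditions that spare ester, epoxide and silyl ether.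

Step 10
Reactants: 15 epoxy ketone
Product: 16 (1S,3R,4R,6S,7R,9E)-1-hydroxy analogue of 15
Conditions: HF·pyridine, pyridine, THF, 0 °C
Reagents that add atoms: none
Why: Buffered fluoride cleavage of the triethylsilyl ether, which is now allylic and unhindered, should leave the epoxy ketone and the ester untouched.

Step 11
Reactants: 16 allylic alcohol
Product: 17 (1S,3R,4R,6S,7R,9E)-1-angelate of 16
Conditions: angelic acid, 2,4,6-trichlorobenzoyl chloride, Et3N, toluene, rt; filter; 16, toluene, 70 °C
Reagents that add atoms: angelic acid, C/C=C(/C)C(=O)O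
Why: Yamaguchi-type mixed-anhydride esterification run without a nucleophilic catalyst or free amine, which avoids Z→E drift to the tiglate and epimerisation at C6, and is helped because the C1 carbinol is allylic and no longer neopentyl after step 9.

Step 12
Reactants: 17 epoxy ketone diester
Product: 18 (1S,3R,4S,5S,6S,7R,9E)-5-alcohol
Conditions: Zn(BH4)2, Et2O, −20 °C; aq NH4Cl
Reagents that add atoms: none
Why: Chelation-controlled reduction of an α,β-epoxy ketone, in which Zn2+ ties the epoxide and carbonyl oxygens syn-periplanar and hydride enters from the ring periphery on the side of the C4 methyl group to give the anti (erythro) epoxy alcohol, 5S.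

Step 13
Reactants: 18 epoxy alcohol
Product: 19 (1S,3R,4S,5S,6S,7R,9R,10S)-5,9,10-triol
Conditions: OsO4 (cat.), NMO, acetone–H2O, 0 °C
Reagents that add atoms: osmium tetroxide, O=[Os](=O)(=O)=O; N-methylmorpholine N-oxide, C[N+]1([O-])CCOCC1; water, O
Why: Upjohn dihydroxylation, in which the strained, most electron-rich (E)-trisubstituted olefin should react first, and in the crown conformer that keeps C1–OAng, C5–OH and the C7 isopropenyl group pseudo-equatorial only its outer face is open, so suprafacial addition gives 9R,10S.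

Step 14
Reactants: 19 triol
Product: 20 target, (1S,3R,4R,5S,6S,7R,9R,10S)
Conditions: Ac2O, pyridine, DMAP (cat.), CH2Cl2, 0 °C → rt
Reagents that add atoms: acetic anhydride, CC(=O)OC(C)=O
Why: DMAP-catalysed acetylation takes the two secondary alcohols at C5 and C9, while the tertiary C10 hydroxyl should stay free at room temperature.

Compound list
1 | 3-[(tert-butyldimethylsilyl)oxy]propanal | O=CCCO[Si](C)(C)C(C)(C)C | starting material
2 | (Z)-tert-butyl[(4-iodopent-3-en-1-yl)oxy]dimethylsilane | C/C(I)=C/CCO[Si](C)(C)C(C)(C)C | intermediate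
3 | (Z)-4-iodopent-3-en-1-ol | C/C(I)=C/CCO | intermediate
4 | (Z)-4-iodopent-3-enal | C/C(I)=C/CC=O | intermediate
5 | (S)-(+)-carvone | CC1=CC[C@@H](CC1=O)C(C)=C | starting material
6 | lithium enolate (C5–OLi, C5=C10, 9α-SnBu3, 7β-isopropenyl) | [Li]OC1=C(C)[C@@H]([Sn](CCCC)(CCCC)CCCC)C[C@H](C(C)=C)C1 | intermediate
7 | lithium aldolate (1S, 10β-side chain) | O=C1C[C@@H](C(C)=C)C[C@H]([Sn](CCCC)(CCCC)CCCC)[C@@]1(C)[C@@H](O[Li])C/C=C(/C)I | intermediate
8 | keto stannane, C1 triethylsilyl ether | O=C1C[C@@H](C(C)=C)C[C@H]([Sn](CCCC)(CCCC)CCCC)[C@@]1(C)[C@@H](O[Si](CC)(CC)CC)C/C=C(/C)I | intermediate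
9 | potassium enolate (C5–OK, C5=C6) | [K]OC1=C[C@@H](C(C)=C)C[C@H]([Sn](CCCC)(CCCC)CCCC)[C@@]1(C)[C@@H](O[Si](CC)(CC)CC)C/C=C(/C)I | intermediate
10 | 6α-hydroxy ketone | O=C1[C@H](O)[C@@H](C(C)=C)C[C@H]([Sn](CCCC)(CCCC)CCCC)[C@@]1(C)[C@@H](O[Si](CC)(CC)CC)C/C=C(/C)I | intermediate
11 | 6β-senecioate, iodo keto stannane | O=C1[C@@H](OC(=O)C=C(C)C)[C@@H](C(C)=C)C[C@H]([Sn](CCCC)(CCCC)CCCC)[C@@]1(C)[C@@H](O[Si](CC)(CC)CC)C/C=C(/C)I | intermediate
12 | (Z)-alkenyllithium | O=C1[C@@H](OC(=O)C=C(C)C)[C@@H](C(C)=C)C[C@H]([Sn](CCCC)(CCCC)CCCC)[C@@]1(C)[C@@H](O[Si](CC)(CC)CC)C/C=C(/C)[Li] | intermediate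
13 | trans-decalinol | O[C@]12C(C)=CC[C@H](O[Si](CC)(CC)CC)[C@]1(C)[C@@H]([Sn](CCCC)(CCCC)CCCC)C[C@H](C(C)=C)[C@@H]2OC(=O)C=C(C)C | intermediate
14 | 3β,4β-epoxy decalinol | O[C@]12[C@]3(C)O[C@@H]3C[C@H](O[Si](CC)(CC)CC)[C@]1(C)[C@@H]([Sn](CCCC)(CCCC)CCCC)C[C@H](C(C)=C)[C@@H]2OC(=O)C=C(C)C | intermediate
15 | ten-membered (9E)-epoxy ketone, C1–OTES | C=C(C)[C@H]1C/C=C(\C)[C@@H](O[Si](CC)(CC)CC)C[C@H]2O[C@@]2(C)C(=O)[C@H]1OC(=O)C=C(C)C | intermediate
16 | (9E)-epoxy ketone, C1–OH | C=C(C)[C@H]1C/C=C(\C)[C@@H](O)C[C@H]2O[C@@]2(C)C(=O)[C@H]1OC(=O)C=C(C)C | intermediate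
17 | (9E)-epoxy ketone, C1 angelate | C=C(C)[C@H]1C/C=C(\C)[C@@H](OC(=O)/C(C)=C\C)C[C@H]2O[C@@]2(C)C(=O)[C@H]1OC(=O)C=C(C)C | intermediate
18 | (5S)-epoxy alcohol | C=C(C)[C@H]1C/C=C(\C)[C@@H](OC(=O)/C(C)=C\C)C[C@H]2O[C@@]2(C)[C@@H](O)[C@H]1OC(=O)C=C(C)C | intermediate
19 | 5,9,10-triol | C=C(C)[C@H]1C[C@@H](O)[C@](C)(O)[C@@H](OC(=O)/C(C)=C\C)C[C@H]2O[C@@]2(C)[C@@H](O)[C@H]1OC(=O)C=C(C)C | intermediate
20 | CNP0416509.1 | C=C(C)[C@H]1C[C@@H](OC(C)=O)[C@](C)(O)[C@@H](OC(=O)/C(C)=C\C)C[C@H]2O[C@@]2(C)[C@@H](OC(C)=O)[C@H]1OC(=O)C=C(C)C | target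

Total steps: 14. The longest linear sequence is 14 steps (1 → 20), and 11 steps from (S)-carvone.

Steps most likely to fail

Step 7. The organolithium may be consumed by proton transfer from C6–H or by attack on the C6 ester. The senecioyl group may migrate to the new tertiary alkoxide before the quench. Attack from the β face would give the cis-fused ring system. The fallback replaces the polar organometallic by a neutral, catalytic carbonyl alkenylation and sets out from 11. Miyaura borylation (B2pin2, PdCl2(PPh3)2, PPh3, KOPh, toluene, 50 °C) should give, with retention, the (Z)-alkenyl pinacolboronate F1. A rhodium-catalysed intramolecular 1,2-addition of the boronate to the ketone ([Rh(OH)(cod)]2, dioxane–H2O, 60 °C) then closes the same ring and returns to 13.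

Step 6. Backside displacement at C6 is slowed by the neighbouring isopropenyl-bearing carbon, so acyl transfer with retention or elimination may take over. The fallback places the hydrogen, not the oxygen, from the open face and sets out from 10. Acylation with retention (3-methylbut-2-enoyl chloride, pyridine, CH2Cl2) gives the 6α-senecioate F2. KHMDS at −78 °C converts it into the potassium enolate F3. Kinetic protonation by 2,6-di-tert-butylphenol from the unhindered α face pushes the acyloxy group to the β face and returns to 11.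

Step 4. Three processes may erode the coupling: proton transfer from the labile β,γ-unsaturated aldehyde to the hindered tetrasubstituted enolate, drift of its double bond into conjugation, and poor simple diastereoselection at C1. The fallback builds the side chain linearly and sets out from 5. Enolate 6 is intercepted with non-enolisable acrolein and then TESOTf to give the vinyl carbinol silyl ether F4. Disiamylborane reacts selectively with the monosubstituted olefin, and NaBO3 then gives the primary alcohol F5. Dess–Martin oxidation gives the aldehyde F6. The iodo ylide of step 1 converts F6 into the (Z)-alkenyl iodide and returns to 8.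

Further compounds
F1 | step 7 | (Z)-alkenyl pinacolboronate | O=C1[C@@H](OC(=O)C=C(C)C)[C@@H](C(C)=C)C[C@H]([Sn](CCCC)(CCCC)CCCC)[C@@]1(C)[C@@H](O[Si](CC)(CC)CC)C/C=C(/C)B1OC(C)(C)C(C)(C)O1
F2 | step 6 | 6α-senecioate (C6 epimer of 11) | O=C1[C@H](OC(=O)C=C(C)C)[C@@H](C(C)=C)C[C@H]([Sn](CCCC)(CCCC)CCCC)[C@@]1(C)[C@@H](O[Si](CC)(CC)CC)C/C=C(/C)I
F3 | step 6 | potassium enolate of F2 | [K]OC1=C(OC(=O)C=C(C)C)[C@@H](C(C)=C)C[C@H]([Sn](CCCC)(CCCC)CCCC)[C@@]1(C)[C@@H](O[Si](CC)(CC)CC)C/C=C(/C)I
F4 | step 4 | vinyl carbinol silyl ether | O=C1C[C@@H](C(C)=C)C[C@H]([Sn](CCCC)(CCCC)CCCC)[C@@]1(C)[C@@H](O[Si](CC)(CC)CC)C=C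
F5 | step 4 | primary alcohol | O=C1C[C@@H](C(C)=C)C[C@H]([Sn](CCCC)(CCCC)CCCC)[C@@]1(C)[C@@H](O[Si](CC)(CC)CC)CCO
F6 | step 4 | aldehyde | O=C1C[C@@H](C(C)=C)C[C@H]([Sn](CCCC)(CCCC)CCCC)[C@@]1(C)[C@@H](O[Si](CC)(CC)CC)CC=O
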